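**Strategy.** The C40 chain is cut at C11=C12 and C11'=C12' (two Wittig reactions of C15 phosphonium salts with the C10 dialdehyde). Each ring–C≡C bond is cut to an enol triflate and (E)-3-methylpent-2-en-4-yn-1-ol. Everything rests on ring A, the cyclohexa-1,3-diene: its methyl-bearing sp2 carbon C5 lies between C6 and C4. C5 and its methyl are therefore inserted as chloro(methyl)carbene into the enol double bond of the silyl enol ether of 2,2-dimethylcyclopentanone. Strain-driven opening of the resulting chlorocyclopropane enlarges the five-membered ring to 2,6,6-trimethylcyclohex-2-enone in one operation, with the C1 gem-dimethyl group, the C5 methyl and the C6 carbonyl correctly placed.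

Key step: step 2

Remark: (E)-3-methylpent-2-en-4-yn-1-ol, (4R,6R)-4-hydroxy-2,2,6-trimethylcyclohexanone and (2E,4E,6E)-2,7-dimethylocta-2,4,6-trienedial are taken as purchasable carotenoid intermediates; ring atoms carry carotenoid numbers (ring A = cyclohexa-1,3-diene end, ring B = hydroxylated end).

**Step 1**
Reactants: 1 2,2-dimethylcyclopentan-1-one
Product: 3 trimethyl[(5,5-dimethylcyclopent-1-en-1-yl)oxy]silane, via lithium enolate 2 (not isolated)
Conditions: lithium diisopropylamide, THF, −78 °C; Me3SiCl, −78 °C to rt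
Reagents that add atoms: chlorotrimethylsilane, C[Si](C)(C)Cl
Why: Silyl enol ether formation: irreversible deprotonation at the only enolisable α-carbon (the other is quaternary) gives one lithium enolate, which chlorotrimethylsilane traps on oxygen.

**Step 2**
Reactants: 3 trimethyl[(5,5-dimethylcyclopent-1-en-1-yl)oxy]silane
Product: 5 2,6,6-trimethylcyclohex-2-en-1-one, via chlorocyclopropane 4 (not isolated)
Conditions: CH3CHCl2, n-BuLi, Et2O, −35 °C to rt; then toluene, 110 °C
Reagents that add atoms: 1,1-dichloroethane, CC(Cl)Cl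
Why: n-BuLi deprotonates 1,1-dichloroethane and the carbenoid CH3CCl2Li transfers chloro(methyl)carbene to the electron-rich enol double bond of 3 (concerted [2+1] cycloaddition, which closes the three-membered ring) to give 4; on heating, the bond shared by the three- and five-membered rings of 4 breaks in a disrotatory cyclopropyl-to-allyl electrocyclic opening as chloride leaves, pushed by the siloxy oxygen, and chloride then removes the silyl group from the 2-siloxyallyl cation, so the six-membered ring arises by one-carbon ring enlargement and not by an end-to-end closure. The closest known reaction type is the halocarbene ring expansion of cyclic silyl enol ethers to 2-substituted cycloalk-2-enones, the siloxy-assisted form of the gem-dihalocyclopropane ring enlargement. The carbonyl carbon becomes C6 of ring A, the carbene carbon with its methyl becomes C5, the former enol CH becomes C4, the two CH2 groups become C3 and C2 and the CMe2 carbon becomes C1; no stereocentre remains in 5, those of 4 being destroyed in the opening. Regiochemistry needs no control, because 1 has a single enolisable α-carbon and the carbene carbon can only enter between the carbonyl carbon and that CH. The selectivity the step does need is stereoelectronic: only the C6 epimer of 4 with chloride endo (cis to the five-membered ring) can open to a cis-cyclohexenyl cation, and a useful share of it is expected from the tendency of chlorine to sit syn to the alkene carbons in chlorocarbene additions, with relief of cyclopropane strain and formation of the conjugated enone driving the opening.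

**Step 3**
Reactants: 5 2,6,6-trimethylcyclohex-2-en-1-one
Product: 7 2,6,6-trimethylcyclohexa-1,3-dien-1-yl trifluoromethanesulfonate, via lithium dienolate 6 (not isolated)
Conditions: lithium diisopropylamide, THF, −78 to 0 °C; PhNTf2, −78 °C to rt
Reagents that add atoms: N-phenylbis(trifluoromethanesulfonimide), O=S(=O)(N(c1ccccc1)S(=O)(=O)C(F)(F)F)C(F)(F)F
Why: Enol triflate formation through vinylogous (γ) deprotonation: with C1 quaternary the base can only remove a C3 proton, and the linear dienolate is triflated on oxygen, which sets both ring A double bonds (C3=C4 and C5=C6) and the leaving group at C6.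

**Step 4**
Reactants: 7 2,6,6-trimethylcyclohexa-1,3-dien-1-yl trifluoromethanesulfonate; 8 (E)-3-methylpent-2-en-4-yn-1-ol
Product: 9 (E)-3-methyl-5-(2,6,6-trimethylcyclohexa-1,3-dien-1-yl)pent-2-en-4-yn-1-ol
Conditions: Pd(PPh3)4 (cat.), CuI (cat.), iPr2NH, DMF, rt
Reagents that add atoms: none
Why: Sonogashira coupling: zerovalent palladium inserts into the C6–O bond of the dienyl triflate and the copper acetylide of 8 is transferred, so the ring–C≡C bond forms with the E geometry of the enynol untouched and the alcohol unprotected.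

**Step 5**
Reactants: 9 (E)-3-methyl-5-(2,6,6-trimethylcyclohexa-1,3-dien-1-yl)pent-2-en-4-yn-1-ol
Product: 10 [(E)-3-methyl-5-(2,6,6-trimethylcyclohexa-1,3-dien-1-yl)pent-2-en-4-yn-1-yl]triphenylphosphonium bromide
Conditions: PPh3·HBr, MeOH, 0 °C to rt
Reagents that add atoms: triphenylphosphine hydrobromide, [Br-].[PH+](c1ccccc1)(c1ccccc1)c1ccccc1
Why: Phosphonium salt formation from an allylic alcohol: the acid ionises the primary allylic alcohol and triphenylphosphine captures the delocalised cation at its unhindered terminus, the standard entry to C15 Wittig salts.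

**Step 6**
Reactants: 11 (4R,6R)-4-hydroxy-2,2,6-trimethylcyclohexan-1-one
Product: 12 (4R,6R)-4-[(tert-butyldimethylsilyl)oxy]-2,2,6-trimethylcyclohexan-1-one
Conditions: tBuMe2SiCl, imidazole, DMF, rt
Reagents that add atoms: tert-butyldimethylsilyl chloride, CC(C)(C)[Si](C)(C)Cl
Why: Silyl ether protection masks the hydroxyl against the amide base of the next step; the C4 stereocentre (R, from the chiral pool) is not touched.

**Step 7**
Reactants: 12 (4R,6R)-4-[(tert-butyldimethylsilyl)oxy]-2,2,6-trimethylcyclohexan-1-one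
Product: 14 (4R)-4-[(tert-butyldimethylsilyl)oxy]-2,6,6-trimethylcyclohex-1-en-1-yl trifluoromethanesulfonate, via lithium enolate 13 (not isolated)
Conditions: lithium diisopropylamide, THF, −78 °C; PhNTf2, −78 °C to rt
Reagents that add atoms: N-phenylbis(trifluoromethanesulfonimide), O=S(=O)(N(c1ccccc1)S(=O)(=O)C(F)(F)F)C(F)(F)F
Why: Enol triflate formation: only C6 of the ketone carries an α-hydrogen (C2 is quaternary), so deprotonation and O-triflation give a single regioisomer; the C6 stereocentre is erased on purpose while C4 (R) is unaffected.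

**Step 8**
Reactants: 14 (4R)-4-[(tert-butyldimethylsilyl)oxy]-2,6,6-trimethylcyclohex-1-en-1-yl trifluoromethanesulfonate; 8 (E)-3-methylpent-2-en-4-yn-1-ol
Product: 15 (E)-5-{(4R)-4-[(tert-butyldimethylsilyl)oxy]-2,6,6-trimethylcyclohex-1-en-1-yl}-3-methylpent-2-en-4-yn-1-ol
Conditions: Pd(PPh3)4 (cat.), CuI (cat.), iPr2NH, DMF, rt
Reagents that add atoms: none
Why: Sonogashira coupling of the hindered enol triflate with the terminal alkyne forms the ring B–C≡C bond without touching the silyl ether, the stereocentre or the E double bond.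

**Step 9**
Reactants: 15 (E)-5-{(4R)-4-[(tert-butyldimethylsilyl)oxy]-2,6,6-trimethylcyclohex-1-en-1-yl}-3-methylpent-2-en-4-yn-1-ol
Product: 16 (1R)-4-[(E)-5-hydroxy-3-methylpent-3-en-1-yn-1-yl]-3,5,5-trimethylcyclohex-3-en-1-ol
Conditions: Bu4NF, THF, 0 °C to rt
Reagents that add atoms: none
Why: Fluoride-mediated desilylation, driven by the strong Si–F bond, frees the secondary alcohol under conditions that leave the enyne and the allylic alcohol alone.

**Step 10**
Reactants: 16 (1R)-4-[(E)-5-hydroxy-3-methylpent-3-en-1-yn-1-yl]-3,5,5-trimethylcyclohex-3-en-1-ol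
Product: 17 {(E)-5-[(4R)-4-hydroxy-2,6,6-trimethylcyclohex-1-en-1-yl]-3-methylpent-2-en-4-yn-1-yl}triphenylphosphonium bromide
Conditions: PPh3·HBr, MeOH, 0 °C to rt
Reagents that add atoms: triphenylphosphine hydrobromide, [Br-].[PH+](c1ccccc1)(c1ccccc1)c1ccccc1
Why: Phosphonium salt formation: only the primary allylic hydroxyl can ionise under the mild acid, so triphenylphosphine is attached there and the secondary, non-allylic (R) carbinol stays free and configurationally intact.

**Step 11**
Reactants: 10 [(E)-3-methyl-5-(2,6,6-trimethylcyclohexa-1,3-dien-1-yl)pent-2-en-4-yn-1-yl]triphenylphosphonium bromide; 18 (2E,4E,6E)-2,7-dimethylocta-2,4,6-trienedial (3 equiv)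
Product: 20 (2E,4E,6E,8E,10E)-2,7,11-trimethyl-13-(2,6,6-trimethylcyclohexa-1,3-dien-1-yl)trideca-2,4,6,8,10-pentaen-12-ynal, via ylide 19 (not isolated)
Conditions: NaOMe, MeOH/CH2Cl2, 0 °C to rt; then EtOAc, 60 °C, dark
Reagents that add atoms: none
Why: Wittig olefination: the semi-stabilised ylide attacks one aldehyde group of the dialdehyde used in excess to form C11=C12, and the sterically strained 11Z isomer is expected to isomerise to E on gentle warming.

**Step 12**
Reactants: 17 {(E)-5-[(4R)-4-hydroxy-2,6,6-trimethylcyclohex-1-en-1-yl]-3-methylpent-2-en-4-yn-1-yl}triphenylphosphonium bromide; 20 (2E,4E,6E,8E,10E)-2,7,11-trimethyl-13-(2,6,6-trimethylcyclohexa-1,3-dien-1-yl)trideca-2,4,6,8,10-pentaen-12-ynal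
Product: 22 (3R)-3',4',7,8,7',8'-hexadehydro-β,β-caroten-3-ol (all-E; CNP0250213.1), via ylide 21 (not isolated)
Conditions: NaOMe, MeOH/CH2Cl2, 0 °C to rt; then EtOAc, 60 °C, dark
Reagents that add atoms: none
Why: Wittig olefination forms C11'=C12' and completes the C40 chain; the free hydroxyl is tolerated by the ylide, the (3R) centre is remote from all reacting sites, and the hindered Z isomer at the new bond should again relax to E on gentle warming.

**Compound list**

1 | 2,2-dimethylcyclopentan-1-one | CC1(C)CCCC1=O | starting material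
2 | lithium 5,5-dimethylcyclopent-1-en-1-olate | [Li+].[O-]C1=CCCC1(C)C | intermediate
3 | trimethyl[(5,5-dimethylcyclopent-1-en-1-yl)oxy]silane | C[Si](C)(C)OC1=CCCC1(C)C | intermediate
4 | 6-chloro-2,2,6-trimethyl-1-(trimethylsilyloxy)bicyclo[3.1.0]hexane (racemic, both C6 epimers) | C[Si](C)(C)OC12C(C)(C)CCC1C2(C)Cl | intermediate
5 | 2,6,6-trimethylcyclohex-2-en-1-one | CC1=CCCC(C)(C)C1=O | intermediate
6 | lithium 2,6,6-trimethylcyclohexa-1,3-dien-1-olate | [Li+].[O-]C1=C(C)C=CCC1(C)C | intermediate
7 | 2,6,6-trimethylcyclohexa-1,3-dien-1-yl trifluoromethanesulfonate | CC1=C(OS(=O)(=O)C(F)(F)F)C(C)(C)CC=C1 | intermediate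
8 | (E)-3-methylpent-2-en-4-yn-1-ol | C#C/C(C)=C/CO | starting material
9 | (E)-3-methyl-5-(2,6,6-trimethylcyclohexa-1,3-dien-1-yl)pent-2-en-4-yn-1-ol | CC1=C(C#C/C(C)=C/CO)C(C)(C)CC=C1 | intermediate
10 | [(E)-3-methyl-5-(2,6,6-trimethylcyclohexa-1,3-dien-1-yl)pent-2-en-4-yn-1-yl]triphenylphosphonium bromide | CC1=C(C#C/C(C)=C/C[P+](c2ccccc2)(c2ccccc2)c2ccccc2)C(C)(C)CC=C1.[Br-] | intermediate
11 | (4R,6R)-4-hydroxy-2,2,6-trimethylcyclohexan-1-one | C[C@@H]1C[C@@H](O)CC(C)(C)C1=O | starting material
12 | (4R,6R)-4-[(tert-butyldimethylsilyl)oxy]-2,2,6-trimethylcyclohexan-1-one | C[C@@H]1C[C@@H](O[Si](C)(C)C(C)(C)C)CC(C)(C)C1=O | intermediate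
13 | lithium (4R)-4-[(tert-butyldimethylsilyl)oxy]-2,6,6-trimethylcyclohex-1-en-1-olate | [Li+].[O-]C1=C(C)C[C@@H](O[Si](C)(C)C(C)(C)C)CC1(C)C | intermediate
14 | (4R)-4-[(tert-butyldimethylsilyl)oxy]-2,6,6-trimethylcyclohex-1-en-1-yl trifluoromethanesulfonate | FC(F)(F)S(=O)(=O)OC1=C(C)C[C@@H](O[Si](C)(C)C(C)(C)C)CC1(C)C | intermediate
15 | (E)-5-{(4R)-4-[(tert-butyldimethylsilyl)oxy]-2,6,6-trimethylcyclohex-1-en-1-yl}-3-methylpent-2-en-4-yn-1-ol | OC/C=C(\C)C#CC1=C(C)C[C@@H](O[Si](C)(C)C(C)(C)C)CC1(C)C | intermediate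
16 | (1R)-4-[(E)-5-hydroxy-3-methylpent-3-en-1-yn-1-yl]-3,5,5-trimethylcyclohex-3-en-1-ol | OC/C=C(\C)C#CC1=C(C)C[C@@H](O)CC1(C)C | intermediate
17 | {(E)-5-[(4R)-4-hydroxy-2,6,6-trimethylcyclohex-1-en-1-yl]-3-methylpent-2-en-4-yn-1-yl}triphenylphosphonium bromide | c1ccc(cc1)[P+](c1ccccc1)(c1ccccc1)C/C=C(\C)C#CC1=C(C)C[C@@H](O)CC1(C)C.[Br-] | intermediate
18 | (2E,4E,6E)-2,7-dimethylocta-2,4,6-trienedial | O=C/C(C)=C/C=C/C=C(\C)C=O | starting material
19 | ylide of 10, [(E)-3-methyl-5-(2,6,6-trimethylcyclohexa-1,3-dien-1-yl)pent-2-en-4-yn-1-ylidene]triphenylphosphorane | CC1=C(C#C/C(C)=C/[CH-][P+](c2ccccc2)(c2ccccc2)c2ccccc2)C(C)(C)CC=C1 | intermediate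
20 | (2E,4E,6E,8E,10E)-2,7,11-trimethyl-13-(2,6,6-trimethylcyclohexa-1,3-dien-1-yl)trideca-2,4,6,8,10-pentaen-12-ynal | CC1=C(C#C/C(C)=C/C=C/C(C)=C/C=C/C=C(C)/C=O)C(C)(C)CC=C1 | intermediate
21 | ylide of 17, {(E)-5-[(4R)-4-hydroxy-2,6,6-trimethylcyclohex-1-en-1-yl]-3-methylpent-2-en-4-yn-1-ylidene}triphenylphosphorane | c1ccc(cc1)[P+](c1ccccc1)(c1ccccc1)[CH-]/C=C(\C)C#CC1=C(C)C[C@@H](O)CC1(C)C | intermediate
22 | (3R)-3',4',7,8,7',8'-hexadehydro-β,β-caroten-3-ol, all-E (CNP0250213.1) | CC1=C(C#C/C(C)=C/C=C/C(C)=C/C=C/C=C(C)/C=C/C=C(\C)C#CC2=C(C)C[C@@H](O)CC2(C)C)C(C)(C)CC=C1 | target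

**Step count and risks**

Total step count: 12. Longest linear sequence: 7 steps (steps 1, 2, 3, 4, 5, 11, 12).

Steps most likely to fail:

1. Step 2. Carbene transfer to the hindered enol ether may be inefficient, and it may deliver mainly the C6 epimer of 4 with chloride exo, which cannot open in the allowed disrotatory sense, so the ring enlargement would stall. The fallback sets out from 3 and comes back at 5. Addition of dibromocarbene (CHBr3, KOtBu, pentane, −20 °C) to 3 should give 6,6-dibromo-2,2-dimethyl-1-(trimethylsilyloxy)bicyclo[3.1.0]hexane F1, in which one bromine is endo by necessity. Warming in toluene should enlarge the ring to 2-bromo-6,6-dimethylcyclohex-2-en-1-one F2. Suzuki–Miyaura methylation of F2 with trimethylboroxine (Pd(PPh3)4, K2CO3, dioxane, 90 °C) then returns to 5.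

2. Step 5. Under HBr the delocalised cation from 9 may be captured away from the primary terminus or lose the 9E geometry, and the acid may add to the ring A diene. The fallback sets out from 9 and comes back at 20. Appel bromination (CBr4, PPh3, 2,6-lutidine, CH2Cl2, −20 °C) should give the allylic bromide 1-[(E)-5-bromo-3-methylpent-3-en-1-yn-1-yl]-2,6,6-trimethylcyclohexa-1,3-diene F3. A Michaelis–Becker reaction with NaP(O)(OEt)2 (THF, 0 °C) should give diethyl [(E)-3-methyl-5-(2,6,6-trimethylcyclohexa-1,3-dien-1-yl)pent-2-en-4-yn-1-yl]phosphonate F4. Horner–Wadsworth–Emmons olefination of excess 18 with the anion of F4 (KOtBu, THF, −20 °C to rt) should then give 20 without acid and with higher E selectivity at C11=C12.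

3. Step 11. Olefination may run on at the second aldehyde group to the symmetrical bis-adduct, and the mono-adduct may be hard to free from excess 18. The fallback sets out from 18 and 10 and comes back at 20. Mono-acetalisation of 18 with 2,2-dimethylpropane-1,3-diol (pyridinium tosylate, toluene, rt) should give (2E,4E,6E)-7-(5,5-dimethyl-1,3-dioxan-2-yl)-2-methylocta-2,4,6-trienal F5. Wittig reaction of F5 with 10 (NaOMe, MeOH/CH2Cl2) should give the 5,5-dimethyl-1,3-dioxan-2-yl acetal of aldehyde 20 F6. Mild hydrolysis (pyridinium tosylate, acetone/water, rt) then returns to 20.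

**Further compounds**

F1 | step 2 | 6,6-dibromo-2,2-dimethyl-1-(trimethylsilyloxy)bicyclo[3.1.0]hexane | C[Si](C)(C)OC12C(C)(C)CCC1C2(Br)Br
F2 | step 2 | 2-bromo-6,6-dimethylcyclohex-2-en-1-one | CC1(C)CCC=C(Br)C1=O
F3 | step 5 | 1-[(E)-5-bromo-3-methylpent-3-en-1-yn-1-yl]-2,6,6-trimethylcyclohexa-1,3-diene | CC1=C(C#C/C(C)=C/CBr)C(C)(C)CC=C1
F4 | step 5 | diethyl [(E)-3-methyl-5-(2,6,6-trimethylcyclohexa-1,3-dien-1-yl)pent-2-en-4-yn-1-yl]phosphonate | CCOP(=O)(OCC)C/C=C(\C)C#CC1=C(C)C=CCC1(C)C
F5 | step 11 | (2E,4E,6E)-7-(5,5-dimethyl-1,3-dioxan-2-yl)-2-methylocta-2,4,6-trienal | O=C/C(C)=C/C=C/C=C(\C)C1OCC(C)(C)CO1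
F6 | step 11 | 5,5-dimethyl-1,3-dioxan-2-yl acetal of aldehyde 20 | CC1=C(C#C/C(C)=C/C=C/C(C)=C/C=C/C=C(C)/C2OCC(C)(C)CO2)C(C)(C)CC=C1
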